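**Time allowed.** The flask gets 3.0 d, and these runs were what I had:

| flask | left-handed substrate | right-handed substrate | gas | free catalyst | remark | time |
|---|---|---|---|---|---|---|
| Sunday's | 0.050 M | 0.050 M | 3.5 mM (held) | 0.5 mol% | run made earlier |  |
| Monday's | 0.050 M | 0.050 M | 3.5 mM (held) | 2 mol% | run made earlier |  |
| Saturday's | 0.10 M | 0.10 M | 3.5 mM (held) | 1 mol% | run made earlier |  |
| flask | 0.050 M | 0.050 M | 3.5 mM (held) | 1 mol% |  | 3.0 d |

| run | time / d | left-handed product / % | right-handed product / % |
|---|---|---|---|
| Sunday's | 0.208 | 8.5 | 3.8 |
| Sunday's | 0.333 | 9.8 | 6.3 |
| Sunday's | 0.625 | 13.1 | 8.5 |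
| Sunday's | 1.25 | 21.1 | 13.7 |
| Sunday's | 2.50 | 24.8 | 14.5 |
| Monday's | 0.500 | 17.5 | 11.6 |
| Monday's | 1.04 | 31.1 | 18.0 |
| Monday's | 1.25 | 33.0 | 21.2 |
| Monday's | 2.08 | 36.5 | 23.0 |
| Monday's | 2.50 | 37.2 | 23.3 |
| Saturday's | 0.208 | 1.4 | 2.6 |
| Saturday's | 0.333 | 5.9 | 4.0 |
| Saturday's | 0.625 | 12.6 | 8.6 |
| Saturday's | 1.25 | 17.7 | 12.2 |
| Saturday's | 2.50 | 25.9 | 16.6 |

(each reading ± 1 percentage point)

- free catalyst is single-handed; left-handed substrate and right-handed substrate are mirror images of each other, charged as a racemate, each of them at the stated concentration
- at the start none of partner is dissolved
- what may be going on: partner + free catalyst + left-handed substrate -> free catalyst + left-handed product; partner + free catalyst + right-handed substrate -> free catalyst + right-handed product; left-handed substrate <-> right-handed substrate; gas <-> partner; partner -> decomposed reagent; free catalyst -> spent catalyst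
- an excess is below zero if the other one leads

- left-handed product and right-handed product together, in percent of the left-handed substrate and right-handed substrate charged together, at 3.0 d
- excess of left-handed product over right-handed product in the product at 3.0 d
- whether the exchange between left-handed substrate and right-handed substrate keeps pace with the reaction: how far the product's excess at 3.0 d gets from its value without exchange to its value with instant exchange (above 80% keeps pace, below 20% hardly takes part, else lags behind)

**Early pace.** I first turned one early reading of each run into a mean rate, the product concentration divided by the time of that reading, and got 48.3 mM d⁻¹ on Sunday, 58.2 mM d⁻¹ on Monday and 67.8 mM d⁻¹ on Saturday. Monday's mean rate exceeded Sunday's by a factor of 1.20 for 4.00 times the loading, so I took the passage of gas into partner as the early rate-limiting step.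

**Doubling gain.** If free catalyst is lost by a first-order step, each doubling of its charge lengthens the time until it falls to a given concentration by a fixed amount, so I supposed that a run's total at a steady supply rises by a fixed step per doubling. So I defined g, the yield gained per doubling of catalyst at fixed gas and substrate concentration and fixed time. Sunday's last total of 39.3% and Monday's of 60.5%, both readings at the same time, lie two doublings apart, so I read g = 11 percentage points, and for the flask, one doubling above Sunday's run, I reckoned 49.9%.

**Two doubts.** Those runs stopped at 2.50 d, but Monday's last interval added 1 point, within the 1.4 points scatter of a sum, so I added nothing. Substrate thins as yield rises, but Sunday's and Monday's runs had the flask's substrate concentrations and their totals lie on either side of my estimate, so g holds this thinning as an average over that span.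

**The excess.** The last excesses of Sunday's, Monday's and Saturday's runs were 26.2%, 23.0% and 21.9%, with a mean of 23.7%. Monday's, at a total of 60.5%, lay 0.70 points below that mean, less than the 2.3 points scatter of that excess, so I read no fall of the excess with yield and expected the mean, with exchange keeping pace.

**The forecast.** It gave 48%, 22% and "keeps pace", holding that the flattening “points to the catalyst dying”; its yield lay 1.9 points below mine.

**The result.** The flask gave 49.5% and 23.9%, and keeps pace, at 97% of the way.

    partner + free catalyst + left-handed substrate → free catalyst + left-handed product (k = 3.60 × 10⁵ M⁻² h⁻¹)
    partner + free catalyst + right-handed substrate → free catalyst + right-handed product (k = 2.20 × 10⁵ M⁻² h⁻¹)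
    left-handed substrate ⇌ right-handed substrate (k = 1.20 h⁻¹)
    gas ⇌ partner, rate k4*(csat - [partner]) (kL = 0.740 h⁻¹)
    partner → decomposed reagent (k = 0.500 h⁻¹)
    free catalyst → spent catalyst (k = 0.110 h⁻¹)

**What ran.** In the flask, free catalyst stood at 45.3% after 0.300 d and 1.91% after 1.50 d, and half of the making of left-handed product up to 3.0 d was done by 0.488 d. At 3.00 d the flask's partner stood at 0.00208 M, its half-life 0.058 d by loss to decomposed reagent against 17 d by making left-handed product, and the flask's total lay 10 points above Sunday's last reading, beside g of 11 points.

**Next flask.** A neighbour with 0.6 mol% of free catalyst lies 0.737 doublings below the flask, so g gave 41.4%; its computed yield was 41.3%.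

Readings and results were computed for an exercise; noise was put on by code.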